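**Retrosynthetic overview** (rings: A = methoxy-bearing ring, B = para-phenylene, C = hydroxy-bearing ring, D = meta-phenylene without further substituent)
1. The target comes from a macrocyclic ketone that carries the ring C oxygen as a benzyl ether; one hydrogenolysis turns the bridge C=O into CH2 and frees the phenol.
2. The macrocyclic ketone comes from an open-chain silyl ether by closing the diaryl ether between the ring A oxygen (the one ortho to OMe) and C4 of ring B, through a fluoride-triggered SNAr on a 4-fluoroaryl ketone. This 19-membered ring is the only ring formed in the route; all four benzene rings are bought.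
3. Enabling feature: on ring B the ether carbon is para to the benzylic carbon of the CH2CH2 bridge to ring C. Carried as a ketone, that bridge carbon puts an acyl group para to C–F and stabilises the Meisenheimer anion; the last step erases it.
4. The open-chain ketone comes from a diaryl ether aldehyde and an α-anilinophosphonate (olefination, then hydrolysis, puts C=O on the ring B side). The aldehyde comes from a ring A styrene and a bromo diaryl ether by hydroboration and B-alkyl Suzuki coupling.
5. The bromo diaryl ether comes from 4-(benzyloxy)-3-hydroxybenzaldehyde and 3-bromophenylboronic acid (Chan–Lam); the styrene comes from isovanillin (silylation, Wittig).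

Key step: step 7

Remark: the target SMILES has no stereodescriptor and the structure has no stereocentre; the macrocycle is taken to be conformationally mobile, so it is one achiral compound and no enantiocontrol is needed.

Step 1
Reactants: 1 isovanillin (3-hydroxy-4-methoxybenzaldehyde)
Product: 3 4-methoxy-3-(triisopropylsilyloxy)benzaldehyde
Conditions: TIPSCl, imidazole, DMF, rt
Reagents that add atoms: 2 triisopropylsilyl chloride, CC(C)[Si](Cl)(C(C)C)C(C)C
Why: Standard silylation of a phenol (TIPSCl/imidazole) should cap the only hydroxyl group of ring A with a base-tolerant group that step 7 later uses as a latent phenoxide.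

Step 2
Reactants: 3 4-methoxy-3-(triisopropylsilyloxy)benzaldehyde
Product: 5 triisopropyl(2-methoxy-5-vinylphenoxy)silane
Conditions: MePPh3Br, KOtBu, THF, 0 °C → rt
Reagents that add atoms: 4 methyltriphenylphosphonium bromide, C[P+](c1ccccc1)(c1ccccc1)c1ccccc1.[Br-]
Why: Wittig methylenation of a non-enolisable aryl aldehyde with methylenetriphenylphosphorane is reliable, and the hindered aryl silyl ether should survive because the alkoxide is used up in forming the ylide.

Step 3
Reactants: 6 4-(benzyloxy)-3-hydroxybenzaldehyde; 7 (3-bromophenyl)boronic acid
Product: 8 4-(benzyloxy)-3-(3-bromophenoxy)benzaldehyde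
Conditions: Cu(OAc)2 (2 equiv), pyridine, 4 Å MS, CH2Cl2, air, rt
Reagents that add atoms: none
Why: Chan–Lam coupling should join the phenol oxygen of ring C to the boron-bearing carbon of ring D oxidatively at room temperature, conditions under which the aryl bromide and the aldehyde are inert.

Step 4
Reactants: 5 triisopropyl(2-methoxy-5-vinylphenoxy)silane; 8 4-(benzyloxy)-3-(3-bromophenoxy)benzaldehyde
Product: 10 4-(benzyloxy)-3-(3-{2-[4-methoxy-3-(triisopropylsilyloxy)phenyl]ethyl}phenoxy)benzaldehyde, via alkylborane 9 (not isolated)
Conditions: 9-BBN, THF, 0 °C → rt; then 8, PdCl2(dppf) (5 mol%), K3PO4 (aq), DMF, 50 °C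
Reagents that add atoms: none
Why: Anti-Markovnikov hydroboration of the styrene with 9-BBN and B-alkyl Suzuki–Miyaura coupling of the resulting primary alkylborane with the aryl bromide should give the saturated two-carbon bridge between rings A and D in one pot, the aldehyde being spared because no B–H is left when 8 is added.

Step 5
Reactants: 11 4-fluorobenzaldehyde
Product: 15 diphenyl [(4-fluorophenyl)(phenylamino)methyl]phosphonate (racemic), via imine 14 (not isolated)
Conditions: aniline, (PhO)2P(O)H, i-PrOH, rt
Reagents that add atoms: 12 aniline, Nc1ccccc1; 13 diphenyl phosphite, O=[PH](Oc1ccccc1)Oc1ccccc1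
Why: Kabachnik–Fields three-component reaction, in which the phosphite adds to the imine formed in the flask; the new stereocentre is formed as a racemate and is destroyed in step 6.

Step 6
Reactants: 10 4-(benzyloxy)-3-(3-{2-[4-methoxy-3-(triisopropylsilyloxy)phenyl]ethyl}phenoxy)benzaldehyde; 15 diphenyl [(4-fluorophenyl)(phenylamino)methyl]phosphonate
Product: 17 2-[4-(benzyloxy)-3-(3-{2-[4-methoxy-3-(triisopropylsilyloxy)phenyl]ethyl}phenoxy)phenyl]-1-(4-fluorophenyl)ethan-1-one (open-chain ketone), via N-aryl enamine 16 (not isolated)
Conditions: NaH, THF, 0 °C → rt; then 2 M HCl (aq), THF, rt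
Reagents that add atoms: water, O
Why: Horner–Wadsworth–Emmons olefination of the aldehyde with the anion of the α-anilinophosphonate should give an N-aryl enamine whose acid hydrolysis places the carbonyl group on the carbon attached to the fluorinated ring B, an established acyl-anion-equivalent route to deoxybenzoins.

Step 7
Reactants: 17 open-chain ketone
Product: 19 macrocyclic ketone (the 19-membered ring of the target in which the bridge carbon on ring B is C=O and the ring C oxygen is a benzyl ether), via cesium phenoxide 18 (not isolated)
Conditions: CsF (2 equiv), DMAc (degassed), 100 °C, Ar; 17 added by syringe pump to a final 2 mM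
Reagents that add atoms: none
Why: Fluoride attacks silicon of the aryl TIPS ether and frees the cesium phenoxide 18 of ring A; its oxygen (ortho to OMe) adds to C4 of ring B, the C–F carbon para to the benzylic ketone, to give a Meisenheimer anion whose charge rests on the carbonyl oxygen, and loss of fluoride restores ring B and returns the fluoride that opens the next silyl ether (addition–elimination SNAr with fluoride relay). The closest known reaction type is the fluoride-promoted condensation of aryl silyl ethers with 4-fluoroaryl ketones used for poly(ether ketone)s, together with SNAr macrocyclisations to diaryl ether cyclophanes. The step closes the 19-membered ring, the only ring made in the route, by end-to-end attack of the phenoxide oxygen on an sp2 carbon of ring B; the three meta-linked rings A, C and D and the two flexible two-atom bridges should let the chain fold without much strain. No stereocentre is formed. Ring closure must win over oligomerisation and O-arylation must win over reactions of the enolisable CH2: slow addition at 2 mM and gradual release of phenoxide from the silyl ether keep the reactive anion dilute, ring C carries its oxygen as a benzyl ether so that ring A offers the only nucleophilic oxygen, ring B carries the only activated C–F, and with no base other than fluoride the mono-anion can cyclise only through its phenoxide/ketone form because the enolate form deactivates ring B.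

Step 8
Reactants: 19 macrocyclic ketone
Product: 22 target macrocycle CNP0132125.0, via keto-phenol 20 (not isolated), via benzylic alcohol 21 (not isolated)
Conditions: H2 (4 atm), 10% Pd/C, HClO4 (cat.), AcOH/EtOAc, 40 °C
Reagents that add atoms: none
Why: Catalytic hydrogenolysis over palladium should cleave the benzyl ether and, under acid, take the aryl ketone through the benzylic alcohol (a transient racemic stereocentre) to the methylene group, while the diaryl ether and methyl ether bonds are inert; the product has no stereocentre.

**Compound list**
1 | isovanillin (3-hydroxy-4-methoxybenzaldehyde) | COc1ccc(C=O)cc1O | starting material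
2 | triisopropylsilyl chloride | CC(C)[Si](Cl)(C(C)C)C(C)C | starting material
3 | 4-methoxy-3-(triisopropylsilyloxy)benzaldehyde | COc1ccc(C=O)cc1O[Si](C(C)C)(C(C)C)C(C)C | intermediate
4 | methyltriphenylphosphonium bromide | C[P+](c1ccccc1)(c1ccccc1)c1ccccc1.[Br-] | starting material
5 | triisopropyl(2-methoxy-5-vinylphenoxy)silane | C=Cc1ccc(OC)c(O[Si](C(C)C)(C(C)C)C(C)C)c1 | intermediate
6 | 4-(benzyloxy)-3-hydroxybenzaldehyde | O=Cc1ccc(OCc2ccccc2)c(O)c1 | starting material
7 | (3-bromophenyl)boronic acid | OB(O)c1cccc(Br)c1 | starting material
8 | 4-(benzyloxy)-3-(3-bromophenoxy)benzaldehyde | O=Cc1ccc(OCc2ccccc2)c(Oc2cccc(Br)c2)c1 | intermediate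
9 | 9-{2-[4-methoxy-3-(triisopropylsilyloxy)phenyl]ethyl}-9-borabicyclo[3.3.1]nonane (alkylborane) | COc1ccc(CCB2C3CCCC2CCC3)cc1O[Si](C(C)C)(C(C)C)C(C)C | intermediate
10 | 4-(benzyloxy)-3-(3-{2-[4-methoxy-3-(triisopropylsilyloxy)phenyl]ethyl}phenoxy)benzaldehyde | COc1ccc(CCc2cccc(Oc3cc(C=O)ccc3OCc3ccccc3)c2)cc1O[Si](C(C)C)(C(C)C)C(C)C | intermediate
11 | 4-fluorobenzaldehyde | O=Cc1ccc(F)cc1 | starting material
12 | aniline | Nc1ccccc1 | starting material
13 | diphenyl phosphite | O=[PH](Oc1ccccc1)Oc1ccccc1 | starting material
14 | (E)-N-(4-fluorobenzylidene)aniline (imine) | Fc1ccc(/C=N/c2ccccc2)cc1 | intermediate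
15 | diphenyl [(4-fluorophenyl)(phenylamino)methyl]phosphonate, racemic | O=P(Oc1ccccc1)(Oc1ccccc1)C(Nc1ccccc1)c1ccc(F)cc1 | intermediate
16 | N-aryl enamine from 10 and 15: ring C–CH=C(NHPh)–C6H4F, E/Z mixture | COc1ccc(CCc2cccc(Oc3cc(C=C(Nc4ccccc4)c4ccc(F)cc4)ccc3OCc3ccccc3)c2)cc1O[Si](C(C)C)(C(C)C)C(C)C | intermediate
17 | 2-[4-(benzyloxy)-3-(3-{2-[4-methoxy-3-(triisopropylsilyloxy)phenyl]ethyl}phenoxy)phenyl]-1-(4-fluorophenyl)ethan-1-one (open-chain ketone) | COc1ccc(CCc2cccc(Oc3cc(CC(=O)c4ccc(F)cc4)ccc3OCc3ccccc3)c2)cc1O[Si](C(C)C)(C(C)C)C(C)C | intermediate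
18 | cesium phenoxide of desilylated 17 | COc1ccc(CCc2cccc(Oc3cc(CC(=O)c4ccc(F)cc4)ccc3OCc3ccccc3)c2)cc1[O-].[Cs+] | intermediate
19 | macrocyclic ketone: target ring with C=O at the bridge carbon on ring B and OBn on ring C | COc1ccc2cc1Oc1ccc(cc1)C(=O)Cc1ccc(OCc3ccccc3)c(c1)Oc1cccc(c1)CC2 | intermediate
20 | macrocyclic keto-phenol: 19 without the benzyl group | COc1ccc2cc1Oc1ccc(cc1)C(=O)Cc1ccc(O)c(c1)Oc1cccc(c1)CC2 | intermediate
21 | macrocyclic benzylic alcohol: 20 with CH(OH) in place of C=O, racemic | COc1ccc2cc1Oc1ccc(cc1)C(O)Cc1ccc(O)c(c1)Oc1cccc(c1)CC2 | intermediate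
22 | target macrocycle CNP0132125.0 | COc1ccc2cc1Oc1ccc(cc1)CCc1ccc(O)c(c1)Oc1cccc(c1)CC2 | target

**Step count**
Total: 8 steps. Longest linear sequence: 6 steps (1, 2, 4, 6, 7, 8); steps 3 and 5 are side branches.

**Steps most likely to fail, with fallbacks**

Step 7 (macrocyclisation). Ring closure may lose to intermolecular etherification, or the enolisable ketone may be consumed by base-induced condensation or oxidation before the phenoxide reaches ring B. The fallback closes the same O–C bond by copper catalysis without the carbonyl group and sets out from aldehyde 10. Wittig reaction with the ylide from (4-bromobenzyl)triphenylphosphonium bromide (KOtBu, THF) should give the bromostilbene F1 as an E/Z mixture. Diimide reduction (TsNHNH2, NaOAc, DME/H2O, reflux) should saturate the alkene without touching C–Br or the benzyl ether and give the bromo bibenzyl F2. TBAF (THF, 0 °C) should free the ring A phenol F3. Intramolecular Ullmann ether coupling (CuI, N,N-dimethylglycine, Cs2CO3, dioxane, 100 °C, high dilution) should give the macrocyclic benzyl ether F4. Hydrogenolysis (H2, Pd/C, EtOAc) should then give the target, so the fallback comes back to the route at 22.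

Step 4 (hydroboration and B-alkyl Suzuki coupling). Residual B–H may reduce the aldehyde of 8, or the alkylborane may undergo protodeboronation or β-hydride elimination faster than transmetalation. The fallback sets out from 5 and 8. A Heck reaction (Pd(OAc)2, P(o-tol)3, Et3N, DMF, 100 °C) should give the (E)-stilbene aldehyde F5. Reduction of its C=C bond with diimide (potassium azodicarboxylate, AcOH, MeOH/THF, rt), which leaves the aldehyde, the benzyl ether and the silyl ether alone, should give 10, where the route is rejoined.

Step 8 (global hydrogenolysis). The deoxygenation may stall at the benzylic alcohol, or the acid may divert the benzylic cation into side reactions. The fallback sets out from 19 and separates the two events. Neutral hydrogenolysis (H2 1 atm, Pd/C, EtOAc, rt) should remove only the benzyl group and allow keto-phenol 20 to be isolated. Ionic hydrogenation (Et3SiH, TFA, CH2Cl2, 0 °C → rt), which passes through alcohol 21, should then give 22. This fallback makes no compound outside the list (F0).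

**Further compounds**
F1 | step 7 | bromostilbene: 10 with CH=CH–C6H4-4-Br in place of CHO, E/Z mixture | COc1ccc(CCc2cccc(Oc3cc(C=Cc4ccc(Br)cc4)ccc3OCc3ccccc3)c2)cc1O[Si](C(C)C)(C(C)C)C(C)C
F2 | step 7 | bromo bibenzyl: F1 with the alkene saturated | COc1ccc(CCc2cccc(Oc3cc(CCc4ccc(Br)cc4)ccc3OCc3ccccc3)c2)cc1O[Si](C(C)C)(C(C)C)C(C)C
F3 | step 7 | ring A phenol: F2 without the silyl group | COc1ccc(CCc2cccc(Oc3cc(CCc4ccc(Br)cc4)ccc3OCc3ccccc3)c2)cc1O
F4 | step 7 | macrocyclic benzyl ether: target with OBn in place of OH on ring C | COc1ccc2cc1Oc1ccc(cc1)CCc1ccc(OCc3ccccc3)c(c1)Oc1cccc(c1)CC2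
F5 | step 4 | (E)-stilbene aldehyde: 10 with CH=CH in place of the CH2CH2 bridge between rings A and D | COc1ccc(/C=C/c2cccc(Oc3cc(C=O)ccc3OCc3ccccc3)c2)cc1O[Si](C(C)C)(C(C)C)C(C)C
F0 | step 8 | none | none
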